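Early times are where to look first, in these runs and for these flasks:

the same everywhere: substrate 0.050 M

|  | partner | reagent | temperature | remark | time |
|---|---|---|---|---|---|
| Sunday's | 0.065 M | 0.060 M | 20 °C | run made earlier |  |
| Friday's | 0.044 M | 0.060 M | 31 °C | run made earlier |  |
| Monday's | 0.098 M | 0.060 M | 20 °C | run made earlier |  |
| Tuesday's | 0.065 M | 0.12 M | 31 °C | run made earlier |  |
| autumn | 0.0650 M (fed, over 8.0 h) | 0.0600 M |  | the addition at 5 °C, then warmed to 25 °C; the feed brings no volume worth counting | 10 h |
| spring | 0.0650 M | 0.0600 M |  | everything together at the start at 5 °C, warmed to 25 °C at 8.0 h | 10 h |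
| dusk | 0.0650 M (fed, over 8.0 h) | 0.0600 M | 25 °C | all else is in the flask from the start; the feed brings no volume worth counting | 10 h |
| summer | 0.0650 M (in portions, 3, over 8.0 h) | 0.0600 M | 25 °C | first portion at the start, last at 8.0 h | 10 h |
| midnight | 0.0650 M | 0.0600 M | 25 °C | everything together at the start | 10 h |

- Sunday's (time / h: target / %, substrate / %): 0.500: 0, 78; 1.50: 3, 67; 3.00: 6, 58; 4.00: 8, 58; 6.00: 12, 59
- Friday's (time / h: target / %, substrate / %): 1.50: 4, 52; 3.00: 5, 49; 5.00: 9, 52; 6.00: 8, 50; 8.00: 9, 51
- Monday's (time / h: target / %, substrate / %): 0.667: 1, 79; 2.00: 4, 67; 4.00: 8, 69; 6.00: 8, 69; 8.00: 11, 65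
- Tuesday's (time / h: target / %, substrate / %): 0.667: 9, 36; 1.33: 15, 26; 2.50: 16, 14; 4.00: 17, 12; 8.00: 15, 6

(standard deviation of a reading: 2 percentage points)

1. which flask leads in amount of target, in percent of the substrate charged ("all alike" within 1.5 percentage points) (autumn / spring / dusk / summer / midnight / all alike)
2. how much target is there at the end, in percent of the substrate charged: autumn
3. how much target is there at the end, in percent of the substrate charged: spring
4. how much target is there at the end, in percent of the substrate charged: dusk
5. how much target is there at the end, in percent of the substrate charged: summer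
6. how much target is there at the end, in percent of the substrate charged: midnight

- the numbers in the tables scatter with a standard deviation of 2 percentage points

In Sunday's run substrate is down to 78% after 0.500 h. With reagent taken at its charge of 0.060 M, that gives a pace of roughly 8.28 L mol⁻¹ h⁻¹. Now call reagent life the time scale on which substrate at its charge takes reagent, one over pace times substrate: 2.41 h. This is your first rung, shorter than the 8.0 h feed of dusk, which is the next one.

The last rung shows after that. From 3.00 h Sunday's substrate stands near 58%, so it took 0.0210 M of the reagent. I put the other 0.0390 M on partner, since Monday's larger partner charge leaves substrate higher, at 69%. Yet Sunday's target still climbs from 6% to 12% by 6.00 h with substrate standing still, so I read target as made over hours from what reagent left behind on both sides.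

Now dusk, by my own reckoning. During one reagent life, a share of 0.302 of the partner has arrived. I count that share as what reagent meets, 0.0196 M, and give the rest of the reagent to substrate, which leaves substrate at 19.2%. Dusk's partner side is then smaller than Sunday's, so I don't expect dusk to beat midnight, which has Sunday's charge. The step from Sunday's 20 °C to dusk's 25 °C stays uncounted here.

The forecast put dusk first with 32%, then summer at 23%, autumn at 17%, midnight at 13% and spring at 7%, saying “so dusk should be best”. The simulation puts spring first at 14.3%, then autumn 12.5%, midnight 9.75%, summer 8.90% and dusk 7.88%.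

    2 second intermediate → homo product (k = 8.73 × 10⁻⁴ L mol⁻¹ s⁻¹, Ea = 74.0 kJ mol⁻¹)
    second intermediate → decomposed reagent (k = 1.28 × 10⁻⁴ s⁻¹, Ea = 94.0 kJ mol⁻¹)
    open intermediate + second intermediate → target (k = 0.00241 L mol⁻¹ s⁻¹, Ea = 54.0 kJ mol⁻¹)
    substrate + reagent → open intermediate (k = 0.00454 L mol⁻¹ s⁻¹, Ea = 49.0 kJ mol⁻¹)
    open intermediate → side product (k = 7.95 × 10⁻⁵ s⁻¹, Ea = 100 kJ mol⁻¹)
    reagent + partner → second intermediate (k = 0.00843 L mol⁻¹ s⁻¹, Ea = 67.0 kJ mol⁻¹)
    (constants at 25 °C)

Reagent life lands near dusk's end: substrate ends at 20.6% against my 19.2%, and partner at 68.8% against my 69.8%. Of the two steps tried, the largest single effect on spring's lead over dusk is the open intermediate's slide to side product: a run without that step cuts the gap from 6.4 points to 1.7 points. In the neighbour of dusk charged with 0.020 M of substrate, reagent life grows to 6.04 h, a share of 0.755 of the feed, which by my count leaves partner at 24.5%. That neighbour flask ends with partner at 37.7% and target at 15.4% of its own substrate charge, a higher percentage than dusk's 7.88%.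

Readings and results were generated by integration for substances that don't exist; scatter was added.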